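If we want the L in a flask of X, E and Q from a single earlier run, we first ask how far the new flask lies outside that run.

| flask | X | E | Q | remark | time |
|---|---|---|---|---|---|
| violet | 0.015 M | 0.030 M | 0.083 M | run made earlier |  |
| birch | 0.015 M | 0.0300 M | 0.0750 M |  | 15 min |
| alder | 0.0040 M | 0.120 M | 0.0200 M |  | 15 min |
| larch | 0.010 M | 0.0300 M | 0.0750 M |  | 15 min |
| cedar | 0.030 M | 0.0300 M | 0.0750 M |  | 15 min |

- violet (time / min: L / %): 1.00: 3; 3.00: 7; 6.00: 14; 10.0: 21

(each reading ± 2 percentage points)

1. ranking by amount of L, in percent of the X charged, from high to low, at 15 min (birch / alder / larch / cedar)
2. the amount of L, in percent of the X charged of the flask you put first, at 15 min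
3. the amount of L, in percent of the X charged of the flask you put last, at 15 min

- no earlier run changes the charge of Q; that part of a forecast is a guess
- a reading or a percentage of Q counts all its forms, free or not

The violet run climbs steadily to 21% of the X charged at 10.0 min, each reading carrying a scatter of 2 percentage points. Suppose E carries X straight to L and stays near its charge. X then decays in a pseudo-first-order way, with a rate constant proportional to E. Integrating that rate makes the logarithm of the fraction left proportional to the charge of E times the time, so the constant drops out when flasks are compared. Taking that product in units of its value at the last violet reading, larch, birch and cedar stand at 1.50 and alder at 6.00; this is the exposure. The fraction left is violet's 79.0% raised to the exposure.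

That gives us 29.8% of L for larch. Cedar has 1.00 E per X against 3.00 in larch, so its E should thin further, and we rank larch, birch, cedar. Alder reckons to 75.7%, but the readings stop at an exposure of 1, and alder lies 4.00 times beyond larch. No reading shows that L survives out there, and no run changes Q, so we hold that figure as conditional and leave alder unplaced.

The forecast, which does place alder, says alder > larch > birch > cedar, with 60% first and 26% last. Its alder figure, lower than ours, comes with the words “I guess about 60%, with wide bounds”.

The flasks give larch > birch > cedar > alder, from 25.6% in larch to 13.1% in alder.

    L + E → Q + G (k = 1.50 M⁻¹ min⁻¹)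
    J → Z (k = 0.210 min⁻¹)
    X + E → Q + J (k = 3.90 M⁻¹ min⁻¹)
    Q + X ⇌ D, settled at all times (K = 5.20 M⁻¹)
    J + E → Q + L (k = 12.0 M⁻¹ min⁻¹)

At an exposure of 1.50, larch at 15 min makes L 1.62 times as fast as it uses it up, each step taken net. Alder falls from 36.8% of L at 7.50 min, exposure 3.00 as charged, to 13.1% at 15 min, exposure 6.00, when its X stands at 0.276%. Larch left until 40 min, exposure 4.00 as charged, holds 23.7%, less than its 25.6% at 15 min.

The data stem from a simulated flask from invented constants, and the scatter is random.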